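Readings and results were generated by integration on assumed constants; the scatter is artificial.

Slowness is what you can count here: in the dawn run intermediate C still reads 35% at 8.00 min, barely off its 36% at 4.00 min, while side product climbs from 12% to 23%.

| flask | substrate | reagent | remark | time |
|---|---|---|---|---|
| noon | 1 M | 0.92 M | run made earlier |  |
| dawn | 1 M | 1.2 M | run made earlier |  |
| dusk | 1 M | 1.3 M | run made earlier |  |
| gamma | 1.0 M | 1.10 M |  | 10 min |
| eta | 1.0 M | 1.60 M |  | 10 min |

| run | time / min | intermediate C / % | substrate / % | side product / % | intermediate B / % | target / % |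
|---|---|---|---|---|---|---|
| noon | 1.33 | 18 | 69 | 0 | 1 | 0 |
| noon | 3.00 | 34 | 53 | 4 | 3 | 4 |
| noon | 4.00 | 32 | 49 | 8 | 7 | 1 |
| noon | 6.00 | 34 | 42 | 11 | 12 | 3 |
| noon | 8.00 | 32 | 32 | 13 | 8 | 5 |
| dawn | 0.500 | 10 | 77 | 0 | 4 | 4 |
| dawn | 1.00 | 22 | 69 | 4 | 0 | 3 |
| dawn | 2.00 | 29 | 54 | 9 | 2 | 5 |
| dawn | 4.00 | 36 | 38 | 12 | 4 | 4 |
| dawn | 8.00 | 35 | 23 | 23 | 11 | 4 |
| dusk | 1.33 | 26 | 62 | 3 | 3 | 1 |
| dusk | 3.00 | 38 | 40 | 14 | 3 | 3 |
| dusk | 4.00 | 36 | 36 | 15 | 7 | 4 |
| dusk | 6.00 | 37 | 20 | 21 | 9 | 2 |
| dusk | 8.00 | 34 | 19 | 26 | 19 | 2 |

(standard deviation of a reading: 2 percentage points)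

- a reading of intermediate B is of its free form alone

- which of these there is most of at the end, counted by the substrate in it, gamma (intermediate C / substrate / side product / intermediate B)
- which of these there is most of at the end, counted by the substrate in it, eta (intermediate C / substrate / side product / intermediate B)
- final amount of the leader among these, as a percentage of the substrate charged, in gamma
- final amount of the leader among these, as a percentage of the substrate charged, in eta

Turn the question round. Dawn's last row has intermediate C above substrate and intermediate B, so I race C against side product. For side product to lead, the standing C must have turned over once into side product: the ratio of side product to C, my turnover count, must reach one.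

Take reagent as a fraction of the substrate charge and assume one unit goes per substrate lost and one per side product made. By its last readings dawn then ends with 0.200 of reagent, and the mean of its first and last reagent, times the run, gives 5.60 min of reagent-time. Its ratio of 0.657 over that gives the turnovers per unit of reagent-time, 0.117 /min, a reading with the scatter of that row; times the mean reagent, it acts as a pseudo-first-order constant.

Gamma, borrowing dawn's leftover, counts 0.763, short of one by 0.237, so I expect C to lead at about dawn's 35%. Eta, borrowing dusk's leftover of 0.230, counts 1.07, barely past one, so I expect side product to lead at about that count times dawn's C, 37.6%.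

The forecast names the same leaders at lower amounts than mine , intermediate C at 33% in gamma and side product at 33% in eta, with the caution “though this is an extrapolation beyond the tested reagent range”.

The flask gives intermediate C at 32.1% in gamma and side product at 40.1% in eta.

    substrate + reagent ⇌ intermediate A (K = 0.630 /M, k = 0.470 /M/min)
    intermediate A → target (k = 0.110 /min)
    intermediate A → intermediate B (k = 0.100 /min)
    intermediate A → intermediate C (k = 2.30 /min)
    intermediate B ⇌ intermediate D (K = 0.230, k = 0.150 /min)
    reagent + intermediate C → side product (k = 0.210 /M/min)
    intermediate C ⇌ intermediate B (K = 17.0, k = 0.0480 /min)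

With gamma's simulated reagent left, 11.7% of its own charge, the count becomes 0.721, against a ratio of 0.680 in the flask. Eta's ratio, 1.49, stands above my 1.07, on the same side of one. Now the neighbour, the gamma flask read at 6.0 min: with 23.1% of its reagent left, the count is 0.477, and it holds side product 16.5% against intermediate C 36.5%, a ratio of 0.452.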